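**Analysis of the target**

Compound 12 (the target) is a diarylmethane: two hexasubstituted benzene rings joined through one methylene carbon (C7), with no ring fusion, no stereocentre and no configurational double bond. Ring A (C1–C6) carries a butanoyl group at C1, hydroxyls at C2, C4 and C6, a methyl group at C3 and the bridge at C5. Ring B (C1'–C6') carries the bridge at C1', hydroxyls at C2' and C6', a methyl group at C3', the only methoxy group at C4' and a butanoyl group at C5'. The two rings are thus the same C-methylated butanoylphloroglucinol and differ in one O-methyl group, which sits on the oxygen that is ortho to the ketone and flanked by the C-methyl group; direct methylation reaches this chelated, hindered oxygen last. Sensitive points are the five free phenols (oxidised in basic, aerated media), the two ortho-hydroxyaryl ketones and above all the C5–C7–C1' bridge, which opens and re-forms through ortho-quinone methides under base or under acid and heat, so that an unsymmetrical dimer can scramble into the two symmetrical ones. Three things make the synthesis hard: (a) joining two nearly identical nucleophilic rings through one carbon without homodimers; (b) putting one methyl group on the C4' oxygen and on none of the other five; (c) a concealed constitutional ambiguity, because an enolate-based ring construction that can use the α-CH2 of a butanoyl or of a propanoyl unit interchangeably turns C3'-methyl/C5'-butanoyl into C-ethyl/propanoyl. The feature the route exploits is the run C3'(CH3)–C4'(OCH3)–C5'(COC3H7)–C6'(OH) of ring B, together with C1' carrying C7 between the hydroxyls at C2' and C6': this is an intact polyketide pattern, so ring B is built from open-chain pieces on a finished ring A, each ring carbon arriving with its substituent.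

**Retrosynthetic reasoning**

12 ⇒ 11. The last cut removes two O-benzyl groups, on the C2 and C6 oxygens of ring A. They are needed because the ring-forming step uses strong base, so ring A must enter it without acidic O–H. They must leave under neutral conditions, since base or hot acid would let the bridge scramble; hydrogenolysis does this, and nothing else in 11 is reducible under those conditions.

11 ⇒ 9 + 6 (through 10). Ring B is cut at C2'–C3' and at C6'–C1', not at the aryl–CH2 bonds. These cuts give two pieces of unambiguous reactivity. Compound 9 holds C6' (ester carbon), C5' (already carrying the butanoyl group), C4' (already carrying the methoxy group) and C3' with its methyl group (the terminal CH2CH3); its most acidic C–H is at C3', vinylogous to both carbonyl groups. Compound 6 holds C2' (lactone carbonyl), C1' (α-CH2), C7 and the whole of ring A. Forward, C3' of 9 must be acylated by the lactone carbonyl of 6 (giving 10); then C1' must close onto the ester carbon with loss of the ester methoxy group and aromatise. The gain is that all six substituents of ring B are fixed by connectivity: the methoxy group can only be at C4' and the bridge only at C1' between two hydroxyls. Homodimers cannot form because ring B does not exist before it is attached to ring A. The C7–C1' bond never has to be made, since it is the Cα–Cβ bond of 4.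

9 ⇒ 7 + 8. The C4'=C5' double bond is cut: condensation of the active methylene of 7 with the orthoester carbon of 8. This is preferred to O-methylation of a triacyl compound, whose propanoyl and butanoyl ketones could not be told apart. Here the methoxy group and the ethyl group arrive on the same carbon from 8.

6 ⇒ 5 ⇒ 3 + 4. The benzyl ethers are removed first; 5 is then cut at C5–C7 and at the lactone C–O bond. Forward, the single free ring carbon of 3 adds to 4 in a conjugate sense and the acid lactonises. The lactone is kept on purpose: it is the activated ester needed in step 5, it protects one phenol, and it does not matter which of the two neighbouring oxygens it uses.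

3 ⇒ 1 + 2. Friedel–Crafts disconnection of the ketone. Because 1 is symmetrical, its two free positions are equivalent and ring A needs no regiocontrol.

**Alternatives that were turned down**

Alternative 1: Disconnection at the two aryl–CH2 bonds (C5–C7 and C7–C1'), the textbook and presumed biosynthetic one. Forward, 3 and the ring B ketone 1-(2,4-dihydroxy-6-methoxy-5-methylphenyl)butan-1-one A1 are condensed with formaldehyde, or one partner is first made into an ortho-quinone methide precursor (Mannich base) and trapped by the other. It was turned down for two structural reasons.
- Both partners are nucleophiles of the same kind with one free carbon each, so one-carbon linking has no inherent preference for the mixed product over the symmetrical dimers A2 (from 3) and A3 (from A1). The stepwise variant does not escape this, because the diarylmethane bonds of such phloroglucinols reopen to the quinone methide under the basic or hot coupling conditions and re-equilibrate.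
- The real problem is only moved into A1. O-Methylation of 3 would take the unchelated para oxygen first, and a C-methyl group introduced after the O-methyl group would go between the two free hydroxyls. A1 therefore needs a protecting-group sequence about as long as the whole route chosen here.

Alternative 2: Disconnection of the C5'–C(=O) bond and the C6'–O bond of ring B in one operation, by an aryne at C5'≡C6' inserted into the C–O bond of butanoic acid. Forward, fluoride acts on 5-(benzyloxy)-3-methoxy-4-methyl-2-(trimethylsilyl)phenyl trifluoromethanesulfonate A4 to give a 3-methoxyaryne. The carboxylate adds to the aryne carbon remote from the methoxy group, which polarises the triple bond so that negative charge builds up next to it. The aryl anion formed beside the methoxy group then takes over the acyl group through a four-membered transition state, giving the ortho-hydroxyaryl ketone A5 with the ketone between OH and OCH3, exactly the ring B pattern. The regiochemistry is right, but the move fails on step economy.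
- A4 is a pentasubstituted arene that needs differentiated oxygens, a directed silylation and a triflation, which is more steps than the whole chosen route.
- Its only product after debenzylation is A1, and the union with ring A is then still Alternative 1 with its scrambling problem.
- Carrying ring A through the aryne step instead would need five protected phenols and a nucleophilic attack on an aryne carbon flanked by the bulky arylmethyl group.

Alternative 3: Disconnection of ring B at C2'–C3' and C5'–C6' ([3+3]). The dienolate of the β-methoxy enone 6-methoxyoct-5-en-4-one A6 serves as the C3'–C4'–C5' unit with the butanoyl group in place. It is diacylated by a malonyl dielectrophile carrying ring A, 2-{[2,4,6-tris(benzyloxy)-3-butanoyl-5-methylphenyl]methyl}propanedioyl dichloride A7; this is the α,α'-diacylation that builds cyclohexane-1,3,5-triones from enol ethers and malonyl dichlorides. It was turned down for four reasons.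
- A6 is one of two nearly identical mono enol ethers of its parent 1,3-diketone and cannot be made from it with control.
- Strong bases deprotonate β-alkoxy enones kinetically at the α'-carbon, here the CH2 of the butanoyl group. Acylation there closes the ring around the wrong carbonyl, which moves an ethyl group onto the ring and leaves the methoxy group outside it.
- With acyclic partners, malonyl dichlorides tend towards C,O-diacylation to pyranones.
- A7 would itself need a malonate to be attached to ring A and three protecting groups.

The chosen route keeps the idea of building ring B on ring A but moves the cuts by one bond, so that C5' is already fully substituted in 9 and a single acidic site dominates.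

Key step: step 5

Remark on the chemistry: 12 has no stereogenic element; 9 and 10 are mixtures of double-bond isomers (10 also racemic at C3') that all converge in step 5, so their SMILES carry no descriptors; 1, 2, 4, 7 and 8 are taken to be catalogue chemicals.

**Steps**

Step 1
Reactants: 1 2-methylbenzene-1,3,5-triol (2-methylphloroglucinol); 2 butanoyl chloride
Product: 3 1-(2,4,6-trihydroxy-3-methylphenyl)butan-1-one
Conditions: AlCl3 (3.5 equiv), PhNO2/CH2Cl2, 0 to 45 °C; then ice/aq. HCl
Reagents that add atoms: none
Why: Friedel–Crafts acylation; the two unsubstituted carbons of 1 are equivalent, so only one C-acyl product can form, the new ketone deactivates the ring towards a second acylation, and any O-acyl product rearranges to 3 under the same conditions (Fries rearrangement).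

Step 2
Reactants: 3 1-(2,4,6-trihydroxy-3-methylphenyl)butan-1-one; 4 prop-2-enoic acid (acrylic acid)
Product: 5 6-butanoyl-5,7-dihydroxy-8-methyl-3,4-dihydro-2H-chromen-2-one
Conditions: Amberlyst-15 (sulfonic acid resin), toluene, 110 °C, Dean–Stark
Reagents that add atoms: none
Why: Acid-catalysed Friedel–Crafts conjugate addition (hydroarylation) of the only free ring carbon C5 to 4, then lactonisation onto a neighbouring hydroxyl, the known route from phenols and acrylic acid to 3,4-dihydrocoumarins. Closure is expected on the C4 oxygen, which lies outside the ketone chelate; closure on the C6 oxygen would cost nothing, since step 5 opens either lactone to the same chain and step 6 removes all benzyl groups. The lactone is at once the C7–C1'–C2' unit, an activated aryl ester and the protection of one phenol.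

Step 3
Reactants: 5 6-butanoyl-5,7-dihydroxy-8-methyl-3,4-dihydro-2H-chromen-2-one
Product: 6 5,7-bis(benzyloxy)-6-butanoyl-8-methyl-3,4-dihydro-2H-chromen-2-one
Conditions: BnBr (2.6 equiv), K2CO3 (3 equiv), DMF, 60 °C
Reagents that add atoms: benzyl bromide, BrCc1ccccc1
Why: Williamson ether synthesis on the two remaining phenols (both ortho to the ketone, hence the warm polar medium); ring A has no free carbon for C-benzylation and the aryl lactone survives anhydrous carbonate. The benzyl ethers remove the acidic protons that would quench the enolate of step 5 and leave under neutral conditions in step 6.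

Step 4
Reactants: 7 methyl 3-oxohexanoate; 8 1,1,1-trimethoxypropane (trimethyl orthopropionate)
Product: 9 methyl 2-butanoyl-3-methoxypent-2-enoate (E/Z mixture)
Conditions: Ac2O (2.5 equiv), ZnCl2 (cat.), 130 °C, low boilers distilled off
Reagents that add atoms: none
Why: Condensation of an active methylene compound with an orthoester, as known for orthoformates and orthoacetates with 1,3-dicarbonyl compounds: the enol of 7 attacks the dialkoxycarbenium ion from 8 and two methoxy groups leave as methanol, which the anhydride takes up. The construction is unambiguous: C4' with its methoxy group and the ethyl group that becomes C3' and its methyl come from 8, and C5', C6' and the butanoyl group come from 7.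

Step 5
Reactants: 9 methyl 2-butanoyl-3-methoxypent-2-enoate; 6 5,7-bis(benzyloxy)-6-butanoyl-8-methyl-3,4-dihydro-2H-chromen-2-one
Product: 11 1-[2,6-bis(benzyloxy)-3-[(3-butanoyl-2,6-dihydroxy-4-methoxy-5-methylphenyl)methyl]-4-hydroxy-5-methylphenyl]butan-1-one, via open-chain keto ester 10 (not isolated)
Conditions: 9 (2.2 equiv), LiN(SiMe3)2 (2.1 equiv), THF, −78 to 0 °C; 6 (1 equiv), −78 °C to rt; then LiN(iPr)2 (4.5 equiv), −78 to 0 °C; aq. HCl
Reagents that add atoms: none
Why: The extended lithium enolate of 9, whose charge is shared by the ester and the ketone through C4'=C5', is acylated at its γ-carbon C3' by the aryl lactone 6 (vinylogous Claisen condensation; the phenoxide leaving group makes 6 a far better acyl donor than an alkyl ester), and 10 is at once deprotonated at the doubly activated C3'–H, which makes this condensation irreversible. LiN(iPr)2 then removes a C1' proton beside the C2' ketone and this enolate attacks the ester carbon C6' in a Dieckmann-type 6-exo-trig (enolexo) closure, the only ring closed in the step; loss of methoxide and of the C1' proton gives the ring B phenoxide. The closest known reaction types are the γ-acylation of lithiated β-methoxy-α,β-unsaturated esters by esters and lactones and the base-induced Claisen cyclisation of 3,5,7-trioxo esters to acylphloroglucinols, the laboratory copy of the polyketide ring closure. No stereocentre is created: the C3' centre and the double-bond geometry of 10 disappear on aromatisation, and the push-pull C4'=C5' bond rotates freely in the anion, so both isomers of 9 reach the U-shaped conformer that cyclises. The first selectivity needed is γ over α and α': C5' is fully substituted and an adduct there cannot be deprotonated and reverts, while warming the enolate to 0 °C with a slight deficit of base before 6 is added lets the kinetically formed cross-conjugated butanoyl enolate equilibrate to the more stable extended one. The second is closure of C1' on the ester and not on the butanoyl carbonyl that shares C5' (aldol mode) or through the C2' enolate oxygen (pyranone): in the delocalised anion the ketone carries the enolate character and the ester remains the carbonyl-like acceptor, an aldolate cannot dehydrate in the aprotic medium and reopens, a pyranone is reopened by the methoxide it releases, and only the Claisen closure ends in an irreversible aromatisation. Since C5' enters with both the ester and the butanoyl group and C4' with its methoxy group, the constitution of ring B follows from the connectivity of 9 and 6 and from no selective alkylation, and the C-ethyl/propanoyl isomer cannot arise because the butanoyl α-carbon has no acceptor within reach of a six-membered closure other than the deactivated C2' enolate.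

Step 6
Reactants: 11 1-[2,6-bis(benzyloxy)-3-[(3-butanoyl-2,6-dihydroxy-4-methoxy-5-methylphenyl)methyl]-4-hydroxy-5-methylphenyl]butan-1-one
Product: 12 1-[3-[(3-butanoyl-2,6-dihydroxy-4-methoxy-5-methylphenyl)methyl]-2,4,6-trihydroxy-5-methylphenyl]butan-1-one
Conditions: H2 (1 atm), 10% Pd/C, EtOAc, rt
Reagents that add atoms: none
Why: Hydrogenolysis of the two aryl benzyl ethers on palladium; the ortho-hydroxyaryl ketones (vinylogous acids) and the diarylmethane are not reduced under these conditions, and the neutral medium avoids base- or acid-induced scrambling of the bridge.

**Compound list**

1 | 2-methylbenzene-1,3,5-triol (2-methylphloroglucinol) | Cc1c(O)cc(O)cc1O | starting material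
2 | butanoyl chloride | CCCC(=O)Cl | starting material
3 | 1-(2,4,6-trihydroxy-3-methylphenyl)butan-1-one | CCCC(=O)c1c(O)cc(O)c(C)c1O | intermediate
4 | prop-2-enoic acid (acrylic acid) | C=CC(=O)O | starting material
5 | 6-butanoyl-5,7-dihydroxy-8-methyl-3,4-dihydro-2H-chromen-2-one | CCCC(=O)c1c(O)c(C)c2OC(=O)CCc2c1O | intermediate
6 | 5,7-bis(benzyloxy)-6-butanoyl-8-methyl-3,4-dihydro-2H-chromen-2-one | CCCC(=O)c1c(OCc2ccccc2)c(C)c2OC(=O)CCc2c1OCc1ccccc1 | intermediate
7 | methyl 3-oxohexanoate | CCCC(=O)CC(=O)OC | starting material
8 | 1,1,1-trimethoxypropane (trimethyl orthopropionate) | CCC(OC)(OC)OC | starting material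
9 | methyl 2-butanoyl-3-methoxypent-2-enoate (E/Z mixture) | CCCC(=O)C(C(=O)OC)=C(OC)CC | intermediate
10 | methyl 7-[2,4-bis(benzyloxy)-3-butanoyl-6-hydroxy-5-methylphenyl]-2-butanoyl-3-methoxy-4-methyl-5-oxohept-2-enoate (racemic, E/Z mixture; formed in the flask in step 5) | CCCC(=O)C(C(=O)OC)=C(OC)C(C)C(=O)CCc1c(O)c(C)c(OCc2ccccc2)c(C(=O)CCC)c1OCc1ccccc1 | intermediate
11 | 1-[2,6-bis(benzyloxy)-3-[(3-butanoyl-2,6-dihydroxy-4-methoxy-5-methylphenyl)methyl]-4-hydroxy-5-methylphenyl]butan-1-one | CCCC(=O)c1c(OCc2ccccc2)c(C)c(O)c(Cc2c(O)c(C)c(OC)c(C(=O)CCC)c2O)c1OCc1ccccc1 | intermediate
12 | 1-[3-[(3-butanoyl-2,6-dihydroxy-4-methoxy-5-methylphenyl)methyl]-2,4,6-trihydroxy-5-methylphenyl]butan-1-one | CCCC(=O)c1c(O)c(C)c(O)c(Cc2c(O)c(C)c(OC)c(C(=O)CCC)c2O)c1O | target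

**Step count and least certain steps**

Total number of steps: 6. Longest linear sequence: 5 steps (1, 2, 3, 5, 6); step 4 is a one-step branch that joins at step 5.

Step 5 (key step). Four processes may interfere:
- slow or oxygen-selective acylation, because the γ-carbanion of 9 is stabilised and secondary and the lactone is hindered;
- ring closure through the enolate oxygen onto the ester before the second deprotonation has taken place;
- aldol-type closure of C1' onto the butanoyl carbonyl, which shares C5' with the ester, followed by dehydration on work-up;
- reaction through the kinetically formed enolate on the butanoyl side.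

All four come from the ketone on C5', which is what lets the step finish ring B in one operation but is also a second acceptor and a second enolisable site.

The fallback takes the ketone out of the ring-forming step; it sets out from 8 and 6 and comes back to the route at 12. Condensation of 8 with dibenzyl propanedioate (Ac2O, ZnCl2 cat., 130 °C) gives dibenzyl 2-(1-methoxypropylidene)propanedioate F1. Its two acceptors are identical esters, so no aldol mode exists and an O-cyclised pyranone is reopened by the alkoxide it releases. The same γ-acylation by 6 and Dieckmann closure give benzyl 3-{[2,4-bis(benzyloxy)-3-butanoyl-6-hydroxy-5-methylphenyl]methyl}-2,4-dihydroxy-6-methoxy-5-methylbenzoate F2. Hydrogenolysis (H2, Pd/C, EtOAc) removes all three benzyl groups to give 3-[(3-butanoyl-2,4,6-trihydroxy-5-methylphenyl)methyl]-2,4-dihydroxy-6-methoxy-5-methylbenzoic acid F3. As a phloroglucinol carboxylic acid, F3 loses carbon dioxide on gentle warming to give 1-[3-[(2,6-dihydroxy-4-methoxy-3-methylphenyl)methyl]-2,4,6-trihydroxy-5-methylphenyl]butan-1-one F4. Hoesch acylation of F4 with butanenitrile (ZnCl2, HCl, Et2O, 0 °C; then water) at C5', the only unsubstituted aromatic carbon of the molecule, gives 12.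

Step 4. An orthoester of propanoic acid is a weaker electrophile than an orthoformate and can lose methanol to a ketene acetal, which the anhydride acetylates; O-acetylation of the enol of 7 competes as well, so conversion may stay low.

The fallback sets out from 7 and comes back at 9. Knoevenagel condensation of 7 with propanal (piperidinium acetate, toluene, Dean–Stark) gives methyl 2-butanoylpent-2-enoate F5. Conjugate addition of methanol (NaOMe cat., MeOH, 0 °C) gives methyl 2-butanoyl-3-methoxypentanoate F6. Selenenylation at C2 (PhSeCl, pyridine, CH2Cl2) gives methyl 2-butanoyl-3-methoxy-2-(phenylselanyl)pentanoate F7. Oxidation (H2O2, 0 °C) and selenoxide syn-elimination, for which the C3 hydrogen is the only one available, give 9.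

Step 2. The ketone lowers the nucleophilicity of C5, so polymerisation of 4, C-acylation by 4 or partial loss of the butanoyl group in hot acid may outrun the hydroarylation.

The fallback sets out from 3 and comes back at 5. A base-mediated three-component reaction of 3 with paraformaldehyde and 2,2-dimethyl-1,3-dioxane-4,6-dione (Et3N cat., MeCN, rt) gives the Michael adduct 5-[(3-butanoyl-2,4,6-trihydroxy-5-methylphenyl)methyl]-2,2-dimethyl-1,3-dioxane-4,6-dione F8. Heating in pyridine (90 °C) lactonises it with loss of acetone to 6-butanoyl-5,7-dihydroxy-8-methyl-2-oxo-3,4-dihydro-2H-chromene-3-carboxylic acid F9 (racemic), which decarboxylates under the same conditions to 5.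

**Further compounds**

F1 | step 5 | dibenzyl 2-(1-methoxypropylidene)propanedioate | CCC(OC)=C(C(=O)OCc1ccccc1)C(=O)OCc1ccccc1
F2 | step 5 | benzyl 3-{[2,4-bis(benzyloxy)-3-butanoyl-6-hydroxy-5-methylphenyl]methyl}-2,4-dihydroxy-6-methoxy-5-methylbenzoate | CCCC(=O)c1c(OCc2ccccc2)c(C)c(O)c(Cc2c(O)c(C)c(OC)c(C(=O)OCc3ccccc3)c2O)c1OCc1ccccc1
F3 | step 5 | 3-[(3-butanoyl-2,4,6-trihydroxy-5-methylphenyl)methyl]-2,4-dihydroxy-6-methoxy-5-methylbenzoic acid | CCCC(=O)c1c(O)c(C)c(O)c(Cc2c(O)c(C)c(OC)c(C(=O)O)c2O)c1O
F4 | step 5 | 1-[3-[(2,6-dihydroxy-4-methoxy-3-methylphenyl)methyl]-2,4,6-trihydroxy-5-methylphenyl]butan-1-one | CCCC(=O)c1c(O)c(C)c(O)c(Cc2c(O)c(C)c(OC)cc2O)c1O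
F5 | step 4 | methyl 2-butanoylpent-2-enoate (E/Z mixture) | CCCC(=O)C(C(=O)OC)=CCC
F6 | step 4 | methyl 2-butanoyl-3-methoxypentanoate (mixture of racemic diastereomers) | CCCC(=O)C(C(=O)OC)C(OC)CC
F7 | step 4 | methyl 2-butanoyl-3-methoxy-2-(phenylselanyl)pentanoate (mixture of racemic diastereomers) | CCCC(=O)C([Se]c1ccccc1)(C(=O)OC)C(OC)CC
F8 | step 2 | 5-[(3-butanoyl-2,4,6-trihydroxy-5-methylphenyl)methyl]-2,2-dimethyl-1,3-dioxane-4,6-dione | CCCC(=O)c1c(O)c(C)c(O)c(CC2C(=O)OC(C)(C)OC2=O)c1O
F9 | step 2 | 6-butanoyl-5,7-dihydroxy-8-methyl-2-oxo-3,4-dihydro-2H-chromene-3-carboxylic acid (racemic) | CCCC(=O)c1c(O)c(C)c2OC(=O)C(C(=O)O)Cc2c1O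
A1 | alternative 1 | 1-(2,4-dihydroxy-6-methoxy-5-methylphenyl)butan-1-one | CCCC(=O)c1c(OC)c(C)c(O)cc1O
A2 | alternative 1 | 1,1'-[methylenebis(2,4,6-trihydroxy-5-methyl-3,1-phenylene)]di(butan-1-one) | CCCC(=O)c1c(O)c(C)c(O)c(Cc2c(O)c(C)c(O)c(C(=O)CCC)c2O)c1O
A3 | alternative 1 | 1,1'-[methylenebis(2,4-dihydroxy-6-methoxy-5-methyl-3,1-phenylene)]di(butan-1-one) | CCCC(=O)c1c(OC)c(C)c(O)c(Cc2c(O)c(C)c(OC)c(C(=O)CCC)c2O)c1O
A4 | alternative 2 | 5-(benzyloxy)-3-methoxy-4-methyl-2-(trimethylsilyl)phenyl trifluoromethanesulfonate | COc1c(C)c(OCc2ccccc2)cc(OS(=O)(=O)C(F)(F)F)c1[Si](C)(C)C
A5 | alternative 2 | 1-[4-(benzyloxy)-2-hydroxy-6-methoxy-5-methylphenyl]butan-1-one | CCCC(=O)c1c(OC)c(C)c(OCc2ccccc2)cc1O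
A6 | alternative 3 | 6-methoxyoct-5-en-4-one | CCCC(=O)C=C(OC)CC
A7 | alternative 3 | 2-{[2,4,6-tris(benzyloxy)-3-butanoyl-5-methylphenyl]methyl}propanedioyl dichloride | CCCC(=O)c1c(OCc2ccccc2)c(C)c(OCc2ccccc2)c(CC(C(Cl)=O)C(Cl)=O)c1OCc1ccccc1
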